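## Retrosynthetic overview
1. The carbonyl carbon is disconnected on both sides at once (C1–O and C1–C2), giving a docosene, carbon monoxide and 2-phenylethanol. Tricosanoic acid is never made and no esterification of it is used.
2. The alkene need not be terminal. A palladium hydride chain-walk lets mid-chain docos-11-ene stand in for docos-1-ene.
3. Docos-11-ene is cut at C11=C12 into two molecules of dodec-1-ene by self-metathesis. Carbon count: 12 + 12 − 2 + 1 = 23.
4. No ring is formed. The only ring, the phenyl group, is bought with 2-phenylethanol, and there is no stereocentre to set.

Assumption: the target has no stereocentre and no C=C bond, so it is achiral and "single enantiomer" simply means the compound itself.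
Assumption: the route has only two steps, so the risk ranking names both and lists step 2 twice, once for each of its two independent weaknesses.

## Route

Step 1
Reactants: 1 dodec-1-ene (two molecules)
Product: 2 docos-11-ene (E/Z about 4:1)
Conditions: second-generation Grubbs catalyst RuCl2(=CHPh)(PCy3)(SIMes) (0.1 mol %), 1,4-benzoquinone (2 mol %), neat, 45 °C, 50 mbar, 6 h; SiO2 plug (hexane), residual 1 distilled off
Reagents that add atoms: none
Why: Olefin self-metathesis (homodimerisation) of an unhindered terminal alkene is fast and is pulled to completion by stripping out ethene, 1,4-benzoquinone traps ruthenium hydrides so that no double-bond migration blurs the C22 chain length, and no stereocentre arises while the E/Z ratio is irrelevant because step 2 erases the alkene.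

Step 2
Reactants: 2 docos-11-ene; 3 carbon monoxide; 4 2-phenylethanol
Product: 6 2-phenylethyl tricosanoate, via docos-1-ene 5 (not isolated)
Conditions: Pd(OAc)2 (1 mol %), 1,2-bis(di-tert-butylphosphinomethyl)benzene (dtbpx, 5 mol %), CH3SO3H (10 mol %), CO (20 bar), 4 (8 equiv), toluene, 90 °C, 72 h, autoclave; NaHCO3 wash, excess 4 distilled off, recrystallisation from acetone
Reagents that add atoms: carbon monoxide [C-]#[O+]; 2-phenylethanol OCCc1ccccc1
Why: Isomerising alkoxycarbonylation (palladium hydride hydroesterification): [Pd(dtbpx)H]+ chain-walks reversibly through all docosene isomers by insertion and beta-hydride elimination, and because the very bulky diphosphine lets only the unbranched acyl derived from the terminal isomer 5 pass the rate-determining alcoholysis by 4, every positional and E/Z isomer funnels into the linear ester with all atoms of 2, 3 and 4 retained, no stereocentre being created.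

## Compound list
1 | dodec-1-ene | CCCCCCCCCCC=C | starting material
2 | docos-11-ene (E/Z about 4:1, SMILES of the major E isomer) | CCCCCCCCCC/C=C/CCCCCCCCCC | intermediate
3 | carbon monoxide | [C-]#[O+] | starting material
4 | 2-phenylethanol | OCCc1ccccc1 | starting material
5 | docos-1-ene (formed in the flask, not isolated) | CCCCCCCCCCCCCCCCCCCCC=C | intermediate
6 | 2-phenylethyl tricosanoate (achiral) | CCCCCCCCCCCCCCCCCCCCCCC(=O)OCCc1ccccc1 | target

## Totals and risks
Total step count: 2
Longest linear sequence: 2 (1 to 2 to 6)

**(a) Step 2, chain-walk and regiocontrol.**
- Risk: the double bond must migrate ten positions. With an alcohol that cleaves the acyl more slowly than methanol, conversion may stall. The 2-methyl-branched ester may also rise above what crystallisation removes.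
- Fallback: drop carbonylation and make the C2–C3 bond by cross-metathesis. It sets out from docos-1-ene 5 used as an isolated compound; 5 is sold, and the fallback under (b) delivers it chain-length pure.
- Compound 5 and 2-phenylethyl acrylate (C=CC(=O)OCCc1ccccc1, 2 equiv) are treated with second-generation Hoveyda–Grubbs catalyst RuCl2(=CH-C6H4-2-OiPr)(SIMes) (1 mol %) and 1,4-benzoquinone (5 mol %) in CH2Cl2 at 40 °C. This gives 2-phenylethyl (E)-tricos-2-enoate F1.
- H2 (1 bar) over Pd/C in EtOAc at room temperature then saturates the enoate without touching the non-benzylic ester C–O bond. The sequence comes back to the route at 6.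

**(b) Step 1, chain-length fidelity.**
- Risk: any ruthenium hydride isomerisation before or after metathesis gives C21 and C23 alkenes. These would end up as homologous esters that cannot be separated from 6.
- Fallback: fix the chain length by a stoichiometric sp3–sp3 coupling instead of metathesis. It sets out from 1.
- Hydroboration of 1 (1.1 equiv) with 9-BBN-H in THF at room temperature gives 9-dodecyl-9-borabicyclo[3.3.1]nonane F2.
- F2 is coupled in the same pot with 10-bromodec-1-ene (C=CCCCCCCCCBr) under Pd(OAc)2 (4 mol %), PCy3 (8 mol %) and K3PO4·H2O in THF at room temperature (alkyl–alkyl Suzuki–Miyaura coupling).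
- The product is docos-1-ene, so the fallback comes back to the route at 5. Here 5 is isolated and fed into step 2 in place of 2. Any alkene migration during the coupling is harmless because step 2 converges all isomers.

**(c) Step 2, the alcohol partner.**
- Risk: under acid at 90 °C, 4 may etherify or dehydrate, and any styrene formed would itself be carbonylated. It may also simply be too slow in the alcoholysis.
- Fallback: separate C–C bond formation from introduction of the alkoxy group. It sets out from 2.
- The chain-walk carbonylation is run in methanol, the nucleophile for which it is best established (Pd(OAc)2, dtbpx, CH3SO3H, CO 20 bar, MeOH, 90 °C). This gives methyl tricosanoate F3, which is crystallised free of branched isomers.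
- Immobilised Candida antarctica lipase B with 4 (1.5 equiv) in toluene at 60 °C and 100 mbar then exchanges the alkoxy group under neutral conditions. The sequence comes back to the route at 6.

## Further compounds
F1 | step 2 | 2-phenylethyl (E)-tricos-2-enoate | CCCCCCCCCCCCCCCCCCCC/C=C/C(=O)OCCc1ccccc1
F2 | step 1 | 9-dodecyl-9-borabicyclo[3.3.1]nonane | CCCCCCCCCCCCB1C2CCCC1CCC2
F3 | step 2 | methyl tricosanoate | CCCCCCCCCCCCCCCCCCCCCCC(=O)OC
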